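**Plan**

- Enabling feature (flavone numbering): ring A carries oxygen only at C5 and C6 and hydrogen at C7 and C8. C5 can therefore be an ester carbon on C4a, C8 a methyl carbon on C8a, and C6–C7 the two carbons of methoxyacetaldehyde.
- Retrosynthetic cuts, in order: the methyl of the C5 ether; C7–C8 and C5–C6 of ring A; O1–C2 and C4–C4a of ring C, giving an arylpropioloyl chloride and methyl acetoacetate.
- The arylpropiolic acid is cut at C3–C4 (CO2), C2–C3 (Corey–Fuchs carbon) and C2–C1' (formyl carbon), back to 1,2,4,5-tetramethoxybenzene.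
- Forward order: ring B is purchased and the hindered C1'–C2 bond is made first; ring C (the pyranone) is closed next; ring A is annulated last; one O-methylation finishes.
- Stereochemistry: the target has no stereocentre; the carbinol centre and alkene geometry that appear in the annulation are lost on aromatisation.

Key step: step 6

Remark: methoxyacetaldehyde is assumed to be used as the anhydrous monomer, distilled immediately before use.

**Step 1**
Reactants: 1 1,2,4,5-tetramethoxybenzene
Product: 3 2,3,5,6-tetramethoxybenzaldehyde, via aryllithium 2 (not isolated)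
Conditions: n-BuLi (1.05 equiv), TMEDA, THF, 0 °C; DMF, 0 °C → rt; 1 M HCl
Reagents that add atoms: N,N-dimethylformamide, CN(C)C=O
Why: Directed ortho-metalation at a ring CH flanked by two methoxy groups (both such positions are equivalent), followed by Bouveault-type formylation of the aryllithium, sets the hindered aryl–carbon bond at the outset.

**Step 2**
Reactants: 3 2,3,5,6-tetramethoxybenzaldehyde
Product: 4 3-(2,2-dibromoethenyl)-1,2,4,5-tetramethoxybenzene
Conditions: CBr4, PPh3, CH2Cl2, 0 °C
Reagents that add atoms: carbon tetrabromide, BrC(Br)(Br)Br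
Why: Corey–Fuchs dibromo-olefination (Wittig reaction of the dibromomethylene ylide formed in the flask) is reliable for ortho,ortho'-dialkoxy benzaldehydes.

**Step 3**
Reactants: 4 3-(2,2-dibromoethenyl)-1,2,4,5-tetramethoxybenzene
Product: 6 3-(2,3,5,6-tetramethoxyphenyl)prop-2-ynoic acid, via lithium acetylide 5 (not isolated)
Conditions: n-BuLi (2.05 equiv), THF, −78 °C; CO2 (dried gas), −78 °C → rt; 1 M HCl
Reagents that add atoms: carbon dioxide, O=C=O
Why: The second stage of the Corey–Fuchs alkyne synthesis (elimination and bromine–lithium exchange) gives the lithium acetylide, which is carboxylated in the same flask.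

**Step 4**
Reactants: 6 3-(2,3,5,6-tetramethoxyphenyl)prop-2-ynoic acid
Product: 7 3-(2,3,5,6-tetramethoxyphenyl)prop-2-ynoyl chloride
Conditions: (COCl)2, DMF (cat.), CH2Cl2, 0 °C → rt; evaporate, use crude
Reagents that add atoms: oxalyl chloride, O=C(Cl)C(=O)Cl
Why: Acid chloride formation through the catalytic chloroiminium (Vilsmeier-type) intermediate; low temperature and removal of HCl with the solvent should limit hydrochlorination of the triple bond.

**Step 5**
Reactants: 7 3-(2,3,5,6-tetramethoxyphenyl)prop-2-ynoyl chloride; 8 methyl acetoacetate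
Product: 10 methyl 2-methyl-4-oxo-6-(2,3,5,6-tetramethoxyphenyl)-4H-pyran-3-carboxylate, via ynone tricarbonyl 9 (not isolated)
Conditions: MgCl2, pyridine, CH2Cl2, 0 °C → rt, then 40 °C; 1 M HCl
Reagents that add atoms: none
Why: Soft-enolisation C-acylation of the magnesium-chelated β-keto ester enolate is followed by 6-endo-dig oxa-Michael addition of the acetyl enol oxygen to the ynone, the classical pyranone synthesis from arylpropioloyl chlorides and acetoacetic esters.

**Step 6**
Reactants: 10 methyl 2-methyl-4-oxo-6-(2,3,5,6-tetramethoxyphenyl)-4H-pyran-3-carboxylate; 11 methoxyacetaldehyde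
Product: 15 5-hydroxy-6-methoxy-2-(2,3,5,6-tetramethoxyphenyl)-4H-chromen-4-one, via lithium aldolate 12 (not isolated), via aldol acetate 13 (not isolated), via propenylpyranone 14 (not isolated)
Conditions: LiN(SiMe3)2 (1.1 equiv), THF, −78 °C; 11 (1.2 equiv), −78 °C; Ac2O (1.3 equiv), −78 → −30 °C; LiN(SiMe3)2 (3.5 equiv), −30 °C → rt; 1 M HCl
Reagents that add atoms: none
Why: Proposed new method: LiN(SiMe3)2 deprotonates the 2-methyl group of 10, which is vinylogous to both the ring ketone and the ester, and the dienolate adds through that carbon (the future C8) to the aldehyde carbon of 11 (future C7); acetylating lithium aldolate 12 to 13 before warming blocks the lactonisation onto the neighbouring ester that toluate-type aldolates undergo and supplies a leaving group for E1cB elimination to propenylpyranone 14. More base then removes an allylic proton from the methoxymethylene carbon (future C6), and the resulting trienolate attacks the ester carbon (future C5) in a 6-exo-trig Dieckmann closure, which can equally be read as a disrotatory six-electron electrocyclisation of the 1-oxidohexatriene resonance form; loss of methoxide and enolisation give ring A as the hydrogen-bonded phenol 15. The closest known reaction types are the vinylogous aldol condensation of 2-methyl-4-pyranones with aldehydes, the Staunton–Weinreb annulation of toluate anions and the amide-base cyclisation of ortho-allyl benzamides to 1-naphthols. No stereocentre remains: the carbinol carbon of 12 is formed as a racemate and becomes sp2 on elimination, and the alkene geometry of 14 does not matter because the delocalised anion can reach the conformer with C7 syn to C4a by bond rotation and reversible proton transfer. The step needs carbon acylation at C6 in preference to C8 or oxygen, which is secured because only C6 can close a six-membered ring and aromatisation makes that closure irreversible, while the hindered silylamide base and the twisted, doubly ortho-substituted aryl group keep nucleophiles away from the aryl-bearing pyranone carbon.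

**Step 7**
Reactants: 15 5-hydroxy-6-methoxy-2-(2,3,5,6-tetramethoxyphenyl)-4H-chromen-4-one
Product: 16 5,6-dimethoxy-2-(2,3,5,6-tetramethoxyphenyl)-4H-chromen-4-one (5,6,2',3',5',6'-hexamethoxyflavone)
Conditions: Me2SO4 (excess), K2CO3, acetone, reflux
Reagents that add atoms: dimethyl sulfate, COS(=O)(=O)OC
Why: Williamson O-methylation of the phenol; excess reagent and prolonged reflux overcome the hydrogen bond to the C4 carbonyl, as is routine for 5-hydroxyflavones.

**Compound list**

1 | 1,2,4,5-tetramethoxybenzene | COc1cc(OC)c(OC)cc1OC | starting material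
2 | (2,3,5,6-tetramethoxyphenyl)lithium | [Li]c1c(OC)c(OC)cc(OC)c1OC | intermediate (not isolated)
3 | 2,3,5,6-tetramethoxybenzaldehyde | O=Cc1c(OC)c(OC)cc(OC)c1OC | intermediate
4 | 3-(2,2-dibromoethenyl)-1,2,4,5-tetramethoxybenzene | BrC(Br)=Cc1c(OC)c(OC)cc(OC)c1OC | intermediate
5 | lithium (2,3,5,6-tetramethoxyphenyl)acetylide | [Li]C#Cc1c(OC)c(OC)cc(OC)c1OC | intermediate (not isolated)
6 | 3-(2,3,5,6-tetramethoxyphenyl)prop-2-ynoic acid | OC(=O)C#Cc1c(OC)c(OC)cc(OC)c1OC | intermediate
7 | 3-(2,3,5,6-tetramethoxyphenyl)prop-2-ynoyl chloride | ClC(=O)C#Cc1c(OC)c(OC)cc(OC)c1OC | intermediate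
8 | methyl acetoacetate | CC(=O)CC(=O)OC | starting material
9 | methyl 2-acetyl-3-oxo-5-(2,3,5,6-tetramethoxyphenyl)pent-4-ynoate | COC(=O)C(C(C)=O)C(=O)C#Cc1c(OC)c(OC)cc(OC)c1OC | intermediate (not isolated)
10 | methyl 2-methyl-4-oxo-6-(2,3,5,6-tetramethoxyphenyl)-4H-pyran-3-carboxylate | COC(=O)c1c(C)oc(-c2c(OC)c(OC)cc(OC)c2OC)cc1=O | intermediate
11 | methoxyacetaldehyde | COCC=O | starting material
12 | lithium 1-methoxy-3-[3-(methoxycarbonyl)-4-oxo-6-(2,3,5,6-tetramethoxyphenyl)-4H-pyran-2-yl]propan-2-olate (racemic) | COCC(O[Li])Cc1oc(-c2c(OC)c(OC)cc(OC)c2OC)cc(=O)c1C(=O)OC | intermediate (not isolated)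
13 | methyl 2-(2-acetoxy-3-methoxypropyl)-4-oxo-6-(2,3,5,6-tetramethoxyphenyl)-4H-pyran-3-carboxylate (racemic) | COCC(OC(C)=O)Cc1oc(-c2c(OC)c(OC)cc(OC)c2OC)cc(=O)c1C(=O)OC | intermediate (not isolated)
14 | methyl 2-[(E)-3-methoxyprop-1-enyl]-4-oxo-6-(2,3,5,6-tetramethoxyphenyl)-4H-pyran-3-carboxylate | COC/C=C/c1oc(-c2c(OC)c(OC)cc(OC)c2OC)cc(=O)c1C(=O)OC | intermediate (not isolated)
15 | 5-hydroxy-6-methoxy-2-(2,3,5,6-tetramethoxyphenyl)-4H-chromen-4-one | COc1cc(OC)c(OC)c(-c2cc(=O)c3c(O)c(OC)ccc3o2)c1OC | intermediate
16 | 5,6-dimethoxy-2-(2,3,5,6-tetramethoxyphenyl)-4H-chromen-4-one (5,6,2',3',5',6'-hexamethoxyflavone) | COc1cc(OC)c(OC)c(-c2cc(=O)c3c(OC)c(OC)ccc3o2)c1OC | target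

**Total step count:** 7

**Longest linear sequence:** 7 steps (from 1; compounds 8 and 11 are purchased)

**Steps most likely to fail**

1. Step 6 (key step).
 - What may go wrong: the lithium aldolate may cyclise onto the neighbouring ester faster than it is acetylated, and the lactone would then open by elimination to a dienyl carboxylate that cannot close. Alternatively, the trienolate may equilibrate its geometry too slowly, so that intermolecular condensation wins.
 - Fallback (stepwise, known reaction types, with an amide in place of the ester), setting out from acid chloride 7 and returning at phenol 15: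
 - C-acylation and ring closure with commercial N,N-diethylacetoacetamide under the conditions of step 5 should give N,N-diethyl-2-methyl-4-oxo-6-(2,3,5,6-tetramethoxyphenyl)-4H-pyran-3-carboxamide F1.
 - Lateral deprotonation with LiN(i-Pr)2 in THF at −78 °C and addition to 11 should give N,N-diethyl-2-(2-hydroxy-3-methoxypropyl)-4-oxo-6-(2,3,5,6-tetramethoxyphenyl)-4H-pyran-3-carboxamide F2, which an amide does not lactonise at low temperature and which is isolated.
 - MsCl and Et3N convert it into N,N-diethyl-2-[3-methoxy-2-(methylsulfonyloxy)propyl]-4-oxo-6-(2,3,5,6-tetramethoxyphenyl)-4H-pyran-3-carboxamide F3, and DBU eliminates this to N,N-diethyl-2-[(E)-3-methoxyprop-1-enyl]-4-oxo-6-(2,3,5,6-tetramethoxyphenyl)-4H-pyran-3-carboxamide F4.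
 - LiN(i-Pr)2 in THF at 0 °C → rt then effects the carbanionic ring closure onto the amide that is known for ortho-allyl benzamides (1-naphthol synthesis), expelling diethylamide and giving 15.

2. Step 5.
 - What may go wrong: O-acylation of the enolate, or conjugate addition of chloride or pyridine to the activated triple bond of the ynoyl chloride, may compete with C-acylation.
 - Fallback (the tricarbonyl is assembled in the reverse order, with no ynoyl chloride), setting out from acid 6 and returning at pyranone 10 through 9:
 - Carbonyldiimidazole converts 6 into 1-(1H-imidazol-1-yl)-3-(2,3,5,6-tetramethoxyphenyl)prop-2-yn-1-one F5.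
 - Masamune-type decarboxylative acylation of magnesium bis(methyl malonate), Mg(O2CCH2CO2Me)2, in THF gives methyl 3-oxo-5-(2,3,5,6-tetramethoxyphenyl)pent-4-ynoate F6.
 - C-acetylation of its magnesium enolate with acetyl chloride (MgCl2, pyridine, CH2Cl2) gives tricarbonyl 9, which closes to 10 as in step 5.

3. Step 3.
 - What may go wrong: excess butyllithium may metalate the last ring position, which is flanked by two methoxy groups like the site lithiated in step 1, leading to double carboxylation.
 - Fallback (no alkyllithium), setting out from aldehyde 3 and returning at acid 6: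
 - Seyferth–Gilbert homologation with dimethyl (1-diazo-2-oxopropyl)phosphonate, K2CO3 and MeOH gives 3-ethynyl-1,2,4,5-tetramethoxybenzene F7.
 - EtMgBr in THF deprotonates only the alkyne; carboxylation of the magnesium acetylide with CO2 and acidification then give 6.

**Further compounds**

F1 | step 6 | N,N-diethyl-2-methyl-4-oxo-6-(2,3,5,6-tetramethoxyphenyl)-4H-pyran-3-carboxamide | CCN(CC)C(=O)c1c(C)oc(-c2c(OC)c(OC)cc(OC)c2OC)cc1=O
F2 | step 6 | N,N-diethyl-2-(2-hydroxy-3-methoxypropyl)-4-oxo-6-(2,3,5,6-tetramethoxyphenyl)-4H-pyran-3-carboxamide (racemic) | CCN(CC)C(=O)c1c(CC(O)COC)oc(-c2c(OC)c(OC)cc(OC)c2OC)cc1=O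
F3 | step 6 | N,N-diethyl-2-[3-methoxy-2-(methylsulfonyloxy)propyl]-4-oxo-6-(2,3,5,6-tetramethoxyphenyl)-4H-pyran-3-carboxamide (racemic) | CCN(CC)C(=O)c1c(CC(COC)OS(C)(=O)=O)oc(-c2c(OC)c(OC)cc(OC)c2OC)cc1=O
F4 | step 6 | N,N-diethyl-2-[(E)-3-methoxyprop-1-enyl]-4-oxo-6-(2,3,5,6-tetramethoxyphenyl)-4H-pyran-3-carboxamide | CCN(CC)C(=O)c1c(/C=C/COC)oc(-c2c(OC)c(OC)cc(OC)c2OC)cc1=O
F5 | step 5 | 1-(1H-imidazol-1-yl)-3-(2,3,5,6-tetramethoxyphenyl)prop-2-yn-1-one | O=C(C#Cc1c(OC)c(OC)cc(OC)c1OC)n1ccnc1
F6 | step 5 | methyl 3-oxo-5-(2,3,5,6-tetramethoxyphenyl)pent-4-ynoate | COC(=O)CC(=O)C#Cc1c(OC)c(OC)cc(OC)c1OC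
F7 | step 3 | 3-ethynyl-1,2,4,5-tetramethoxybenzene | C#Cc1c(OC)c(OC)cc(OC)c1OC
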